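## Retrosynthetic overview

- Numbering: the lactone is O1–C2(=O)–C3–C4–C5. Ring A is the 3-hydroxy-4,5-dimethoxyphenyl group on the exocyclic C3=CH. Ring B is the 4-hydroxy-3-methoxyphenyl group on the CH2 at C4.
- The exocyclic C3=CH bond is made last, by aldol addition and elimination between the saturated (4R)-lactone and the ring A aldehyde. Both phenols are carried as triisopropylsilyl (TIPS) ethers.
- The plan rests on this feature: in the saturated lactone the only stereocentre, C4, sits between two CH2 groups (C3 and C5), and O1 separates C5 from the carbonyl C2. Removing O1 from the O1–C5 bond joins C5 to C2 and leaves a 3-(arylmethyl)cyclobutanone with a mirror plane, so one enantioselective Baeyer–Villiger oxygen insertion creates O1–C5, the five-membered ring and C4 together.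
- The cyclobutanone comes from the allyl group of eugenol by (2+2) cycloaddition with dichloroketene, followed by dechlorination.
- Ring order: rings A and B are bought, the cyclobutane is formed in step 2 and expanded to the γ-lactone in step 4, and no further ring is made.

Key step: step 4

Assumption: the ligand antipode (L- or D-proline series) that leads to the R-lactone is settled in a trial run by chiral HPLC and chemical correlation. The route is written for the antipode that gives 8.

## Route

Step 1
Reactants: 1 eugenol
Product: 2 (4-allyl-2-methoxyphenoxy)triisopropylsilane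
Conditions: TIPSCl, imidazole, DMF, rt
Reagents that add atoms: chlorotriisopropylsilane (TIPSCl), CC(C)[Si](Cl)(C(C)C)C(C)C
Why: Imidazole-promoted O-silylation of a phenol, in which the bulky silyl ether is preferred to an acetal such as a methoxymethyl ether because Cl3CCOCl/ZnCl2 in step 2 would split an acetal, whereas ArO–TIPS tolerates ZnCl2, Zn/AcOH, peracid, LiN(iPr)2 and DBU and falls to fluoride at the end.

Step 2
Reactants: 2 (4-allyl-2-methoxyphenoxy)triisopropylsilane; 3 trichloroacetyl chloride
Product: 5 rac-2,2-dichloro-3-{[3-methoxy-4-(triisopropylsilyloxy)phenyl]methyl}cyclobutan-1-one, via dichloroketene 4 (not isolated)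
Conditions: Zn–Cu couple, Et2O/DME, slow addition of 3, rt → gentle reflux
Reagents that add atoms: none
Why: Thermal (2+2) ketene–alkene cycloaddition in which the electrophilic carbonyl carbon of 4 (from zinc dechlorination of 3) bonds to the terminal alkene carbon so that CCl2 ends up next to the substituted carbon, DME ties up ZnCl2, and the one stereocentre formed is racemic and irrelevant because step 3 makes the ring prochiral.

Step 3
Reactants: 5 rac-2,2-dichloro-3-{[3-methoxy-4-(triisopropylsilyloxy)phenyl]methyl}cyclobutan-1-one
Product: 6 3-{[3-methoxy-4-(triisopropylsilyloxy)phenyl]methyl}cyclobutan-1-one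
Conditions: Zn dust, AcOH, rt
Reagents that add atoms: none
Why: Reductive dehalogenation of an α,α-dichloroketone through zinc enolates that AcOH protonates, which removes both chlorines and leaves a cyclobutanone with a mirror plane through C=O and the substituted carbon while the aryl silyl and methyl ethers stay inert.

Step 4
Reactants: 6 3-{[3-methoxy-4-(triisopropylsilyloxy)phenyl]methyl}cyclobutan-1-one
Product: 8 (4R)-4-{[3-methoxy-4-(triisopropylsilyloxy)phenyl]methyl}oxolan-2-one, via Criegee adduct 7 (not isolated)
Conditions: Sc(OTf)3 (5 mol%), C2-symmetric N,N′-dioxide ligand from proline 2,6-diisopropylanilide with a (CH2)3 linker (5.5 mol%), mCPBA (slow addition), EtOAc, −20 °C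
Reagents that add atoms: 3-chloroperbenzoic acid (mCPBA), O=C(OO)c1cccc(Cl)c1
Why: This is an asymmetric Baeyer–Villiger oxidation, the known desymmetrisation of prochiral 3-substituted cyclobutanones with Sc(OTf)3/N,N′-dioxide catalysts: the ketone bound to trivalent scandium takes up the peracid to give Criegee adduct 7, and the ring CH2 whose C–C bond lies antiperiplanar to the O–O bond shifts from carbon to oxygen as 3-chlorobenzoate leaves. The lactone ring is not closed from an open chain but arises by four-to-five ring expansion, the 1,2-shift creating O1–C5 while C2–C3, C3–C4 and C4–C5 come unchanged from the cyclobutane, and release of ring strain lets the oxidation run at low temperature. C4 is not touched and becomes stereogenic only because one of the two enantiotopic CH2 groups migrates, a choice made by the chiral pocket of the ligand, which should hold the puckered ring with its pseudo-equatorial arylmethyl group turned away from the anilide walls so that only one CH2 reaches the antiperiplanar alignment. There is no regiochemical issue because both α-carbons are CH2 groups of equal migratory aptitude, and the only other oxidisable site, electron-rich ring B, should be inert to the peracid at this temperature once its phenol is silylated. The selectivity at risk is the enantioselectivity, which the uncatalysed background oxidation erodes and which low temperature, slow addition of the peracid and a weakly coordinating ester solvent are meant to protect.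

Step 5
Reactants: 9 3-hydroxy-4,5-dimethoxybenzaldehyde
Product: 10 3,4-dimethoxy-5-(triisopropylsilyloxy)benzaldehyde
Conditions: TIPSCl, imidazole, DMF, rt
Reagents that add atoms: chlorotriisopropylsilane (TIPSCl), CC(C)[Si](Cl)(C(C)C)C(C)C
Why: Imidazole-promoted O-silylation of the ring A phenol removes the acidic proton that would quench the enolate in step 6, and using the same group as on ring B allows one final deprotection.

Step 6
Reactants: 8 (4R)-4-{[3-methoxy-4-(triisopropylsilyloxy)phenyl]methyl}oxolan-2-one; 10 3,4-dimethoxy-5-(triisopropylsilyloxy)benzaldehyde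
Product: 12 (3S,4R)-3-{hydroxy[3,4-dimethoxy-5-(triisopropylsilyloxy)phenyl]methyl}-4-{[3-methoxy-4-(triisopropylsilyloxy)phenyl]methyl}oxolan-2-one (mixture of carbinol epimers), via lithium enolate 11 (not isolated)
Conditions: LiN(iPr)2 (commercial solution), THF, −78 °C; then 10, −78 °C; AcOH quench at −78 °C
Reagents that add atoms: none
Why: Directed aldol addition of a lactone lithium enolate to a non-enolisable aldehyde, in which the aldehyde approaches C3 anti to the C4 arylmethyl group (3,4-trans), the carbinol centre forms as an epimer mixture, both new centres are erased in step 7, and the non-acidic C4 is untouched.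

Step 7
Reactants: 12 aldol adduct (carbinol epimers)
Product: 14 (3E,4R)-3-{[3,4-dimethoxy-5-(triisopropylsilyloxy)phenyl]methylidene}-4-{[3-methoxy-4-(triisopropylsilyloxy)phenyl]methyl}oxolan-2-one, via mesylate 13 (not isolated)
Conditions: MsCl, Et3N, CH2Cl2, 0 °C; then DBU, 0 °C → rt, short contact time
Reagents that add atoms: methanesulfonyl chloride, CS(=O)(=O)Cl (its atoms stand in 13 only and leave again on the way to 14)
Why: Mesylation followed by β-elimination of E1cB type, in which DBU removes the acidic C3–H and the enolate expels mesylate from either carbinol epimer through the conformer that places ring A anti to the lactone carbonyl, converging on the cinnamate-like, thermodynamically preferred E-alkene.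

Step 8
Reactants: 14 bis(triisopropylsilyl) ether of the target
Product: 15 (3E,4R)-3-[(3-hydroxy-4,5-dimethoxyphenyl)methylidene]-4-[(4-hydroxy-3-methoxyphenyl)methyl]oxolan-2-one
Conditions: Bu4NF, AcOH, THF, 0 °C
Reagents that add atoms: none
Why: Fluoride-induced cleavage of both aryl silyl ethers (strong Si–F bond, phenoxide leaving groups), buffered with AcOH so that no basic species can remove C4–H of the unsaturated lactone, open the lactone or isomerise the alkene.

## Compound list

1 | eugenol (4-allyl-2-methoxyphenol) | C=CCc1ccc(O)c(OC)c1 | starting material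
2 | (4-allyl-2-methoxyphenoxy)triisopropylsilane | C=CCc1ccc(O[Si](C(C)C)(C(C)C)C(C)C)c(OC)c1 | intermediate
3 | trichloroacetyl chloride | ClC(=O)C(Cl)(Cl)Cl | starting material
4 | dichloroketene (formed in the flask) | ClC(Cl)=C=O | intermediate
5 | rac-2,2-dichloro-3-{[3-methoxy-4-(triisopropylsilyloxy)phenyl]methyl}cyclobutan-1-one | O=C1CC(Cc2ccc(O[Si](C(C)C)(C(C)C)C(C)C)c(OC)c2)C1(Cl)Cl | intermediate
6 | 3-{[3-methoxy-4-(triisopropylsilyloxy)phenyl]methyl}cyclobutan-1-one (achiral, prochiral) | O=C1CC(Cc2ccc(O[Si](C(C)C)(C(C)C)C(C)C)c(OC)c2)C1 | intermediate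
7 | Criegee adduct, 1-hydroxy-3-{[3-methoxy-4-(triisopropylsilyloxy)phenyl]methyl}cyclobutyl 3-chlorobenzenecarboperoxoate (scandium-bound in the flask) | OC1(OOC(=O)c2cccc(Cl)c2)CC(Cc2ccc(O[Si](C(C)C)(C(C)C)C(C)C)c(OC)c2)C1 | intermediate
8 | (4R)-4-{[3-methoxy-4-(triisopropylsilyloxy)phenyl]methyl}oxolan-2-one | COc1cc(C[C@H]2COC(=O)C2)ccc1O[Si](C(C)C)(C(C)C)C(C)C | intermediate
9 | 3-hydroxy-4,5-dimethoxybenzaldehyde | COc1cc(C=O)cc(O)c1OC | starting material
10 | 3,4-dimethoxy-5-(triisopropylsilyloxy)benzaldehyde | COc1cc(C=O)cc(O[Si](C(C)C)(C(C)C)C(C)C)c1OC | intermediate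
11 | lithium enolate of 8 (4R, formed in the flask) | COc1cc(C[C@H]2COC([O-])=C2)ccc1O[Si](C(C)C)(C(C)C)C(C)C.[Li+] | intermediate
12 | (3S,4R)-aldol adduct, 3,4-trans, carbinol carbon as epimer mixture | COc1cc(C[C@H]2COC(=O)[C@@H]2C(O)c2cc(O[Si](C(C)C)(C(C)C)C(C)C)c(OC)c(OC)c2)ccc1O[Si](C(C)C)(C(C)C)C(C)C | intermediate
13 | methanesulfonate of 12 (3S,4R, formed in the flask) | COc1cc(C[C@H]2COC(=O)[C@@H]2C(OS(C)(=O)=O)c2cc(O[Si](C(C)C)(C(C)C)C(C)C)c(OC)c(OC)c2)ccc1O[Si](C(C)C)(C(C)C)C(C)C | intermediate
14 | (3E,4R)-3-{[3,4-dimethoxy-5-(triisopropylsilyloxy)phenyl]methylidene}-4-{[3-methoxy-4-(triisopropylsilyloxy)phenyl]methyl}oxolan-2-one | COc1cc(C[C@H]2COC(=O)/C2=C/c2cc(O[Si](C(C)C)(C(C)C)C(C)C)c(OC)c(OC)c2)ccc1O[Si](C(C)C)(C(C)C)C(C)C | intermediate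
15 | (3E,4R)-3-[(3-hydroxy-4,5-dimethoxyphenyl)methylidene]-4-[(4-hydroxy-3-methoxyphenyl)methyl]oxolan-2-one (CNP0187799.1) | COc1cc(C[C@H]2COC(=O)/C2=C/c2cc(O)c(OC)c(OC)c2)ccc1O | target

## Step count and risks

Total step count: 8.
Longest linear sequence: 7 steps (steps 1, 2, 3, 4, 6, 7, 8 from eugenol). Step 5 is a one-step side branch.

**Step 4.**
- Risk: the two enantiotopic CH2 groups may be told apart only in part. The controlling aryl group is insulated from the ring by a CH2, and the uncatalysed peracid oxidation of the strained ketone competes with the catalysed one.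
- Fallback: the enantiotopic-group selection is moved from the migration to a deprotonation.
- From 6, the C2-symmetric chiral base lithium bis(1-phenylethyl)amide (antipode chosen for the R series), with Et3SiCl present as internal quench in THF at −100 °C, should give the triethylsilyl enol ether F1.
- Ozonolysis of its C=C bond (CH2Cl2/MeOH, −78 °C, ozone dosed to spare ring B) with NaBH4 reduction in the same flask should give the hydroxy acid F2.
- F2 lactonises on mildly acidic work-up and comes back to the route at 8.

**Step 7.**
- Risk: three processes threaten this step.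
  - The elimination may deliver the alkene with incomplete E selectivity.
  - DBU may remove C4–H of the product, which moves the double bond into the ring and erodes the C4 configuration.
  - The electron-rich benzylic sulfonate may ionise before it eliminates.
- Fallback: a Horner–Wadsworth–Emmons olefination replaces steps 6 and 7.
- From 8, LiN(iPr)2 and then ClP(O)(OEt)2 in THF at −78 °C should give the ketene acetal phosphate F3.
- With further LiN(iPr)2, F3 undergoes the 1,3-shift of phosphorus from oxygen to carbon, giving the α-phosphono lactone F4.
- The sodium salt of F4 (NaH, THF, 0 °C) condenses with aldehyde 10 under the usual E preference of stabilised phosphonates. The sequence comes back to the route at 14, and the product never meets an amidine base.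

**Step 2.**
- Risk: the unactivated monosubstituted alkene may trap the ketene more slowly than the ketene oligomerises. ZnCl2 may also trigger acylation of the electron-rich ring or migration of the allyl double bond.
- Fallback: a keteniminium (2+2) cycloaddition, free of zinc and chlorine.
- From 2, N,N-dimethylacetamide, Tf2O and 2,4,6-collidine in ClCH2CH2Cl at reflux generate N,N-dimethylketeniminium triflate F5.
- F5 adds to the alkene with the same regiochemistry to give the cyclobutaniminium triflate F6.
- Aqueous hydrolysis of F6 comes back to the route at 6, so step 3 falls away.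

## Further compounds

F1 | step 4 | triethyl{[(3R)-3-{[3-methoxy-4-(triisopropylsilyloxy)phenyl]methyl}cyclobut-1-en-1-yl]oxy}silane | COc1cc(C[C@H]2C=C(O[Si](CC)(CC)CC)C2)ccc1O[Si](C(C)C)(C(C)C)C(C)C
F2 | step 4 | (3R)-4-hydroxy-3-{[3-methoxy-4-(triisopropylsilyloxy)phenyl]methyl}butanoic acid | COc1cc(C[C@@H](CO)CC(=O)O)ccc1O[Si](C(C)C)(C(C)C)C(C)C
F3 | step 7 | diethyl (4R)-4-{[3-methoxy-4-(triisopropylsilyloxy)phenyl]methyl}-4,5-dihydrofuran-2-yl phosphate | COc1cc(C[C@H]2COC(OP(=O)(OCC)OCC)=C2)ccc1O[Si](C(C)C)(C(C)C)C(C)C
F4 | step 7 | diethyl [(4S)-4-{[3-methoxy-4-(triisopropylsilyloxy)phenyl]methyl}-2-oxooxolan-3-yl]phosphonate (same spatial arrangement at C4 as in 8, descriptor changed by priority only; C3 epimers) | COc1cc(C[C@H]2COC(=O)C2P(=O)(OCC)OCC)ccc1O[Si](C(C)C)(C(C)C)C(C)C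
F5 | step 2 | N,N-dimethylketeniminium triflate | C=C=[N+](C)C.[O-]S(=O)(=O)C(F)(F)F
F6 | step 2 | N-(3-{[3-methoxy-4-(triisopropylsilyloxy)phenyl]methyl}cyclobutylidene)-N-methylmethanaminium triflate | C[N+](C)=C1CC(Cc2ccc(O[Si](C(C)C)(C(C)C)C(C)C)c(OC)c2)C1.[O-]S(=O)(=O)C(F)(F)F
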